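## Structural features

The target is a 14-membered carbocycle (C1–C14) with an isopropyl group on C1, methyl groups on C4 and C12, a hydroxymethyl group (C19) on C8 and a hydroxyl on C13. C3 and C4 are bridged by an oxirane whose C4 is fully substituted (methyl, oxygen, C3, C5). This oxirane sits directly on the (E)-configured C1=C2 alkene, which is conjugated with the C14 ketone, so C14–C1=C2–C3–O is one γ,δ-epoxy enone. The five stereocentres form three islands: C3/C4 (adjacent, on the oxirane), C12/C13 (adjacent, methyl and hydroxyl) and the isolated C8. They are separated by three or more methylene or carbonyl carbons, so none can steer another through the ring. Three groups are fragile: C8 is α to the C9 ketone and β to the free C19 hydroxyl (epimerisation, dehydration, loss of formaldehyde under base); C13/C14 is an α-ketol; and the vinyl oxirane opens with acid, with hydrogen fluoride and with zerovalent late metals. The real difficulty is the oxygenated quaternary C4 in a defined relation to C3 inside a flexible ring, together with a ring closure that must leave two enolisable ketones alone. The key step uses the fact that C4, with its methyl, its oxygen and both carbon neighbours, is the carbinol carbon of a terpene alcohol whose vinyl CH becomes C3. The ring is therefore closed at C2–C3 by adding a C2 alkenylmetal to a C3 aldehyde, and the C4 oxygen then closes the oxirane onto C3.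

## Logic of the disconnections

**41 back to 38 (C3–O bond of the oxirane).** The C4 oxygen is already in place, so the oxirane is opened at C3–O to the sulfonate 40, which comes from 39 and the carbinol 38. This keeps the vinyl oxirane out of every earlier step. The forward closure is a 3-exo-tet displacement with inversion at C3, so 38 must be 3R,4R (hydroxyl syn to the C4 oxygen) to give the 3S,4R oxirane with C2 and C5 cis. The silyl ethers are removed with acidic fluoride before the base is added, so the oxirane never meets hydrogen fluoride and the β-oxygenated C9 ketone never meets basic fluoride.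

**38 back to 36 (C2–C3, the ring bond).** Cutting here opens the ring to an acyclic chain with an alkenyl iodide at C2 and an aldehyde at C3 and removes one stereocentre. The forward step must add only to the aldehyde and not to the C9 and C14 ketones, keep the E geometry of C1=C2, pick the correct aldehyde face, and outrun oligomerisation.

**36 back to 32 (C3=CH2 cleavage, oxidation levels at C9 and C14, C19 ether).** The aldehyde of 36 is the ozonolysis product of the terminal vinyl group of 34. Both ketones of 34 come from the carbinols of 33, and 33 is the primary silyl ether of triol 32. The enolisable and hydride-sensitive ketones thus appear only two steps before the ring closure. The forward demands are ozonolysis of the terminal alkene beside an electron-poor iodo-enone and silylation of the primary hydroxyl beside two secondary ones.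

**32 back to 12 and 29 (C8–C9, with C19 as an imide carbonyl).** C8 is the only stereocentre not taken from the chiral pool. An auxiliary-controlled syn aldol between imide 12 and aldehyde 29 sets it and joins two fragments of similar size in adduct 31. Reductive removal of the auxiliary gives the C19 alcohol. Because a hydride is used here, C14 travels through this stage as an acetate, which the same hydride removes.

**12 back to 1 (N–C19, C7=C8, and the trisubstituted alkene of the terpene).** Imide 12 comes from acid 9 and auxiliary 10. Acid 9 comes through esters 8 and 7 from aldehyde 4 and phosphonate 5, which supplies C8 and C19. Aldehyde 4 is the ozonolysis product of silyl ether 2, made from 1. The quaternary C4 is bought with its oxygen and is never touched. The forward demands are cleavage of the trisubstituted alkene while the vinyl group survives, and conjugate reduction that spares the vinyl group.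

**29 back to 22 (C9=C cleavage, C14 level, C2–I and C1–C2).** Aldehyde 29 is the ozonolysis product of acetate 27, which is the reduced and acetylated form of iodo-enone 25. The iodide of 25 replaces the enol oxygen of 24, and the formyl carbon of 24 (C2) is attached to C1 of ketone 22. The forward demands are enolisation at C1 and not at C13, and the E geometry of the iodide.

**22 back to 20 and 21 (C14–C1).** The isobutyl ketone is cut to N-methoxy-N-methyl amide 20 and organomagnesium 21, which brings C1 and the isopropyl group. The forward step must stop at the ketone.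

**20 back to 13 and 14 (C13–O).** Amide 20 is the silyl ether of 19, which comes from hydroxy imide 18. The C13 hydroxyl is introduced by oxidation of the enolate of imide 16, made from acid 13 and auxiliary 14. C12 comes unchanged from 13, and the auxiliary must override the small bias of the adjacent C12 methyl.

## Other disconnections considered

**Alternative 1:** The cut is C7–C8. Beforehand the ring is held as a 14-membered lactone between the C19 carboxyl and an allylic oxygen on C5, with C6=C7 as a vinyl group on C5. In the forward step the ester enolate, with the C9 hydroxyl as its alkoxide, is O-silylated and undergoes an Ireland–Claisen [3,3] shift. This makes C7–C8, breaks C5–O and converts the lactone into the carbocyclic acid A1.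
- In its favour: the ring is first closed through a C–O bond, which is at least as dependable as any C–C macrocyclisation. The C–C bond then forms in a concerted step without metal. C19 arrives at the carboxyl level. Both oxirane stereocentres are fixed before the ring exists, so no oxirane centre depends on a macrocyclisation; on control of C3 this is better than the chosen plan.
- Against it here: a strong amide base and a silyl chloride must act on a β-hydroxy ester that already carries a vinyl oxirane. The chair or boat shape of the transition state is dictated by the medium ring, so the configuration at C8 is hard to predict. A1 has three positions at the wrong level: C5=C6 must be saturated next to the oxirane and beside C1=C2, the acid must be reduced, and C9 and C14 must be oxidised while C13 and C19 stay protected.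
- Comparison: the chosen plan needs two steps after ring formation and A1 needs six or more. Mechanistically a thermal pericyclic step is cleaner than an organochromium addition. Structurally the chosen plan carries no oxirane through any basic or reductive step.

**Alternative 2:** The cut is both bonds from C3 to the oxirane (C3–C4 and C3–O). In the forward step an allylic sulfonium ylide at C3 adds to a C4 methyl ketone. The resulting alkoxide displaces the sulfur group, closing the ring and the oxirane at once to give A2.
- In its favour: ring, C–C bond and oxirane form in one operation with no sulfonate and no separate closure. At this stage it is better in step economy than the chosen plan, and it needs no transition metal.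
- Against it here: both oxirane stereocentres are created together during a macrocyclisation, including the quaternary C4 that the chosen plan buys ready-made. The two faces of a methyl ketone differ only by methyl against a chain. Addition of semi-stabilised allyl ylides is reversible, so the relative configuration follows betaine equilibria, and such ylides also undergo [2,3] shifts and γ-attack. A2 carries C9 and C14 as silyl ethers, so it still needs selective removal of two triethylsilyl groups, a double oxidation and a final desilylation, all on the vinyl oxirane.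
- Comparison: the step count after ring formation is about equal to the chosen plan. The chosen plan has one uncertain stereocentre (C3) and a route that can use either epimer; A2 has two uncertain centres and no such escape.

**Alternative 3:** The cut is C9–C10, taken as a C9≡C10 triple bond. In the forward step a diyne with methyl end caps undergoes ring-closing alkyne metathesis with a molybdenum alkylidyne catalyst, releasing but-2-yne A4 and giving cycloalkyne A3.
- In its favour: the ring closure creates no stereocentre, which is better than the chosen plan. Alkyne metathesis is well suited to 14-membered rings and leaves the E alkene and silyl ethers untouched. The oxirane can be set beforehand by reagent-controlled epoxidation. On reliability of the closure itself it is the equal or the better.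
- Against it here: the alkyne must become a ketone at C9 and not at C10. This needs removal of the 4-methoxybenzyl group, a silicon tether on the C19 oxygen, intramolecular hydrosilylation and Tamao–Fleming oxidation. The basic peroxide of that oxidation meets the vinyl oxirane and generates the base-sensitive β-hydroxy ketone. C13 and C14 carry the same silyl group, so a global desilylation and a selective allylic oxidation follow. The propargylic C8 centre cannot be made by an aldol.
- Comparison: five to six steps follow the ring closure against two in the chosen plan. Mechanistically the metathesis is more predictable than the chromium addition. Structurally the chosen plan keeps the oxirane out of all oxidative steps.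

Key step: step 21

Remark: atoms are numbered C1–C14 around the ring starting at the isopropyl-bearing alkene carbon; C19 is the hydroxymethyl carbon.

Assumption: the oxazoline sulfonamide ligand in step 21 is taken as whichever antipode directs the alkenyl group to the Re face of the C3 aldehyde (3R carbinol).

## Route

Step 1
Reactants: 1 (R)-linalool
Product: 2 (3R)-3,7-dimethyl-3-(triethylsilyloxy)octa-1,6-diene
Conditions: Et3SiOTf, 2,6-lutidine, CH2Cl2, −78 → 0 °C
Reagents that add atoms: triethylsilyl trifluoromethanesulfonate, CC[Si](CC)(CC)OS(=O)(=O)C(F)(F)F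
Why: Silylation of a tertiary alcohol with a silyl triflate and a hindered pyridine base; the carbinol centre (future C4) is not involved and keeps its configuration.

Step 2
Reactants: 2 (3R)-3,7-dimethyl-3-(triethylsilyloxy)octa-1,6-diene
Product: 4 (4R)-4-methyl-4-(triethylsilyloxy)hex-5-enal, via secondary ozonide 3 (not isolated)
Conditions: O3 (1.0 equiv, Sudan red 7B end point), CH2Cl2, −78 °C; then PPh3, −78 °C → rt
Reagents that add atoms: ozone, [O-][O+]=O
Why: Ozonolysis with reductive work-up; the electron-rich trisubstituted alkene reacts far faster than the hindered monosubstituted vinyl group next to the silyloxy carbon, and the dye marks the end point.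

Step 3
Reactants: 4 (4R)-4-methyl-4-(triethylsilyloxy)hex-5-enal; 5 trimethyl phosphonoacetate
Product: 7 methyl (2E,6R)-6-methyl-6-(triethylsilyloxy)octa-2,7-dienoate, via sodium phosphonate carbanion 6 (not isolated)
Conditions: NaH, THF, 0 °C; then 4, 0 °C → rt
Reagents that add atoms: none
Why: Horner–Wadsworth–Emmons olefination adds C8 and C19; the stabilised carbanion should give the (E)-enoate, and the geometry is lost in the next step anyway.

Step 4
Reactants: 7 methyl (2E,6R)-6-methyl-6-(triethylsilyloxy)octa-2,7-dienoate
Product: 8 methyl (6R)-6-methyl-6-(triethylsilyloxy)oct-7-enoate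
Conditions: Mg turnings, MeOH, 0 °C → rt
Reagents that add atoms: none
Why: Dissolving-metal conjugate reduction of an enoate by magnesium in methanol; electron transfer goes only to the conjugated ester, so the isolated vinyl group is spared, and the methyl ester rules out ester exchange.

Step 5
Reactants: 8 methyl (6R)-6-methyl-6-(triethylsilyloxy)oct-7-enoate
Product: 9 (6R)-6-methyl-6-(triethylsilyloxy)oct-7-enoic acid
Conditions: LiOH, THF/MeOH/H2O, rt; then 1 M HCl to pH 4, 0 °C
Reagents that add atoms: lithium hydroxide, [Li+].[OH-]
Why: Saponification of an unhindered methyl ester; the tertiary triethylsilyl ether is stable to aqueous base and to brief cold acidification.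

Step 6
Reactants: 9 (6R)-6-methyl-6-(triethylsilyloxy)oct-7-enoic acid; 10 (4R)-4-benzyl-1,3-oxazolidin-2-one
Product: 12 (4R)-4-benzyl-3-[(6R)-6-methyl-6-(triethylsilyloxy)oct-7-enoyl]-1,3-oxazolidin-2-one, via mixed pivalic anhydride 11 (not isolated)
Conditions: tBuCOCl, Et3N, THF, −20 °C; then LiCl, 10, −20 °C → rt
Reagents that add atoms: none
Why: N-acylation of the oxazolidinone through a mixed anhydride activated by lithium chloride; attack occurs at the less hindered carbonyl of the anhydride.

Step 7
Reactants: 13 (3R)-3,7-dimethyloct-6-enoic acid [(R)-citronellic acid]; 14 (4S)-4-benzyl-1,3-oxazolidin-2-one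
Product: 16 (4S)-4-benzyl-3-[(3R)-3,7-dimethyloct-6-enoyl]-1,3-oxazolidin-2-one, via mixed pivalic anhydride 15 (not isolated)
Conditions: tBuCOCl, Et3N, THF, −20 °C; then LiCl, 14, −20 °C → rt
Reagents that add atoms: none
Why: Same mixed-anhydride N-acylation as in step 6; the C12 methyl centre is β to the carbonyl and is not at risk.

Step 8
Reactants: 16 (4S)-4-benzyl-3-[(3R)-3,7-dimethyloct-6-enoyl]-1,3-oxazolidin-2-one
Product: 18 (4S)-4-benzyl-3-[(2S,3R)-2-hydroxy-3,7-dimethyloct-6-enoyl]-1,3-oxazolidin-2-one, via sodium enolate 17 (not isolated)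
Conditions: NaN(SiMe3)2, THF, −78 °C; then 2-(phenylsulfonyl)-3-phenyloxaziridine, −78 °C; AcOH quench
Reagents that add atoms: 2-(phenylsulfonyl)-3-phenyloxaziridine, O=S(=O)(c1ccccc1)N1OC1c1ccccc1
Why: Evans asymmetric enolate hydroxylation; the chelated (Z)-sodium enolate is oxidised on the face away from the benzyl group, which sets C13 as S, and the auxiliary should dominate the small bias of the C12 methyl.

Step 9
Reactants: 18 (4S)-4-benzyl-3-[(2S,3R)-2-hydroxy-3,7-dimethyloct-6-enoyl]-1,3-oxazolidin-2-one
Product: 19 (2S,3R)-2-hydroxy-N-methoxy-N,3,7-trimethyloct-6-enamide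
Conditions: MeNH(OMe)·HCl, AlMe3, CH2Cl2, 0 °C → rt
Reagents that add atoms: N,O-dimethylhydroxylamine hydrochloride, CNOC.Cl
Why: Aluminium amide transamination to the Weinreb amide; the aluminium alkoxide of the free α-hydroxyl directs attack to the exocyclic carbonyl, and the non-basic conditions should not epimerise C13.

Step 10
Reactants: 19 (2S,3R)-2-hydroxy-N-methoxy-N,3,7-trimethyloct-6-enamide
Product: 20 (2S,3R)-2-(tert-butyldimethylsilyloxy)-N-methoxy-N,3,7-trimethyloct-6-enamide
Conditions: tBuMe2SiOTf, 2,6-lutidine, CH2Cl2, 0 °C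
Reagents that add atoms: tert-butyldimethylsilyl trifluoromethanesulfonate, CC(C)(C)[Si](C)(C)OS(=O)(=O)C(F)(F)F
Why: Silylation of a hindered secondary alcohol with the silyl triflate; the robust ether protects C13 through organometallic, enolate and hydride steps.

Step 11
Reactants: 20 (2S,3R)-2-(tert-butyldimethylsilyloxy)-N-methoxy-N,3,7-trimethyloct-6-enamide; 21 isobutylmagnesium bromide
Product: 22 (5S,6R)-5-(tert-butyldimethylsilyloxy)-2,6,10-trimethylundec-9-en-4-one
Conditions: THF, 0 °C → rt; then H2O and aq. NH4Cl
Reagents that add atoms: none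
Why: Weinreb ketone synthesis; the chelated tetrahedral adduct persists until work-up, so addition stops at the ketone, and C14–C1 is formed with C1 and the isopropyl group in place.

Step 12
Reactants: 22 (5S,6R)-5-(tert-butyldimethylsilyloxy)-2,6,10-trimethylundec-9-en-4-one
Product: 24 (1Z,4S,5R)-4-(tert-butyldimethylsilyloxy)-1-hydroxy-5,9-dimethyl-2-(propan-2-yl)deca-1,8-dien-3-one (enol form of the 2-formyl ketone), via lithium enolate 23 (not isolated)
Conditions: LiN(iPr)2, THF, −78 °C; then HCO2CH2CF3, −78 °C; aq. NH4Cl
Reagents that add atoms: 2,2,2-trifluoroethyl formate, O=COCC(F)(F)F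
Why: Kinetic deprotonation should take the methylene C1 and not the hindered silyloxy methine C13; crossed Claisen formylation with the activated formate then adds C2, and the product is held as the hydrogen-bonded enol.

Step 13
Reactants: 24 (1Z,4S,5R)-4-(tert-butyldimethylsilyloxy)-1-hydroxy-5,9-dimethyl-2-(propan-2-yl)deca-1,8-dien-3-one
Product: 25 (1E,4S,5R)-4-(tert-butyldimethylsilyloxy)-1-iodo-5,9-dimethyl-2-(propan-2-yl)deca-1,8-dien-3-one
Conditions: PPh3, I2, Et3N, MeCN, 0 °C → rt
Reagents that add atoms: iodine, II
Why: The enol oxygen is activated as an oxyphosphonium ion and replaced by iodide through addition–elimination, the known conversion of β-dicarbonyl enols into β-iodo enones; reversible iodide addition should settle on the (E) isomer, in which iodine avoids the acyl group.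

Step 14
Reactants: 25 (1E,4S,5R)-4-(tert-butyldimethylsilyloxy)-1-iodo-5,9-dimethyl-2-(propan-2-yl)deca-1,8-dien-3-one
Product: 27 (1E,4S,5R)-4-(tert-butyldimethylsilyloxy)-1-iodo-5,9-dimethyl-2-(propan-2-yl)deca-1,8-dien-3-yl acetate (both C3 epimers; this carbon is C14), via aluminium alkoxide 26 (not isolated)
Conditions: iBu2AlH, CH2Cl2, −78 °C; then Ac2O, pyridine, DMAP, −78 → 0 °C
Reagents that add atoms: acetic anhydride, CC(=O)OC(C)=O
Why: 1,2-Reduction of the enone by the aluminium hydride and acylation of the aluminium alkoxide in the same flask; this hides C14 from the hydride of step 17, which also removes the acetate, and the C14 configuration is irrelevant because step 19 re-oxidises it.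

Step 15
Reactants: 27 (1E,4S,5R)-4-(tert-butyldimethylsilyloxy)-1-iodo-5,9-dimethyl-2-(propan-2-yl)deca-1,8-dien-3-yl acetate
Product: 29 (4R,5S,7E)-5-(tert-butyldimethylsilyloxy)-8-iodo-4-methyl-1-oxo-7-(propan-2-yl)oct-7-en-6-yl acetate (both C6 epimers), via secondary ozonide 28 (not isolated)
Conditions: O3 (1.0 equiv, Sudan red 7B end point), CH2Cl2, −78 °C; then PPh3, −78 °C → rt
Reagents that add atoms: ozone, [O-][O+]=O
Why: Ozonolysis of the electron-rich trisubstituted alkene gives the C9 aldehyde; the alkenyl iodide is deactivated by iodine and the allylic acetate and should not react at the end point.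

Step 16
Reactants: 12 (4R)-4-benzyl-3-[(6R)-6-methyl-6-(triethylsilyloxy)oct-7-enoyl]-1,3-oxazolidin-2-one; 29 (4R,5S,7E)-5-(tert-butyldimethylsilyloxy)-8-iodo-4-methyl-1-oxo-7-(propan-2-yl)oct-7-en-6-yl acetate
Product: 31 (4R)-4-benzyl-3-[(2R,3S,6R,7S,9E)-8-acetoxy-7-(tert-butyldimethylsilyloxy)-3-hydroxy-10-iodo-6-methyl-2-[(4R)-4-methyl-4-(triethylsilyloxy)hex-5-en-1-yl]-9-(propan-2-yl)dec-9-enoyl]-1,3-oxazolidin-2-one (both C8 epimers of the acyl chain; this carbon is C14), via dibutylboron enolate 30 (not isolated)
Conditions: nBu2BOTf, iPr2NEt, CH2Cl2, 0 °C; then 29, −78 → 0 °C; pH 7 buffer, MeOH, H2O2, 0 °C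
Reagents that add atoms: none
Why: Evans syn aldol; the (Z)-boron enolate reacts through a Zimmerman–Traxler chair with the benzyl group shielding one face, which sets C8 (S in the target once C19 is reduced) and forms C8–C9; the syn C9 carbinol is oxidised later.

Step 17
Reactants: 31 syn-aldol imide of step 16
Product: 32 (2S,3S,6R,7S,9E)-7-(tert-butyldimethylsilyloxy)-10-iodo-6-methyl-2-[(4R)-4-methyl-4-(triethylsilyloxy)hex-5-en-1-yl]-9-(propan-2-yl)dec-9-ene-1,3,8-triol (both C8 epimers)
Conditions: LiBH4, MeOH (2 equiv), THF, 0 °C → rt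
Reagents that add atoms: none
Why: Reductive cleavage of the N-acyl oxazolidinone gives the C19 primary alcohol and frees the auxiliary; the same hydride reduces off the C14 acetate, while the alkenyl iodide and the silyl ethers are inert.

Step 18
Reactants: 32 triol of step 17
Product: 33 (2S,3S,6R,7S,9E)-1,7-bis(tert-butyldimethylsilyloxy)-10-iodo-6-methyl-2-[(4R)-4-methyl-4-(triethylsilyloxy)hex-5-en-1-yl]-9-(propan-2-yl)dec-9-ene-3,8-diol (both C8 epimers)
Conditions: tBuMe2SiCl (1.1 equiv), imidazole, CH2Cl2, −20 → 0 °C
Reagents that add atoms: tert-butyldimethylsilyl chloride, CC(C)(C)[Si](C)(C)Cl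
Why: Rate-selective silylation of the primary C19 hydroxyl; the two secondary hydroxyls (C9 and C14) are both flanked by branched carbons and should stay free.

Step 19
Reactants: 33 diol of step 18
Product: 34 (2S,6R,7S,9E)-1,7-bis(tert-butyldimethylsilyloxy)-10-iodo-6-methyl-2-[(4R)-4-methyl-4-(triethylsilyloxy)hex-5-en-1-yl]-9-(propan-2-yl)dec-9-ene-3,8-dione
Conditions: Dess–Martin periodinane, pyridine, CH2Cl2, 0 °C → rt
Reagents that add atoms: none
Why: Hypervalent iodine oxidation of both secondary carbinols in one operation; the C14 epimers converge on the (E)-iodo-enone, and the buffered non-basic medium should leave the now enolisable C8 centre alone.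

Step 20
Reactants: 34 diketone of step 19
Product: 36 (2R,6S,10R,11S,13E)-11-(tert-butyldimethylsilyloxy)-6-[(tert-butyldimethylsilyloxy)methyl]-14-iodo-2,10-dimethyl-7,12-dioxo-13-(propan-2-yl)-2-(triethylsilyloxy)tetradec-13-enal, via secondary ozonide 35 (not isolated)
Conditions: O3 (1.0 equiv, Sudan red 7B end point), CH2Cl2, −78 °C; then PPh3, −78 °C → rt
Reagents that add atoms: ozone, [O-][O+]=O
Why: Ozonolysis of the terminal vinyl group exposes the C3 aldehyde; the only other alkene is the electron-poor iodo-enone, which should be much slower, and the aldehyde has a quaternary α-carbon and cannot enolise.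

Step 21
Reactants: 36 seco aldehyde of step 20
Product: 38 (1E,3R,4R,8S,12R,13S)-13-(tert-butyldimethylsilyloxy)-8-[(tert-butyldimethylsilyloxy)methyl]-3-hydroxy-4,12-dimethyl-1-(propan-2-yl)-4-(triethylsilyloxy)cyclotetradec-1-ene-9,14-dione, via alkenylchromium species 37 (not isolated)
Conditions: CrCl2, N-{2-[4-(propan-2-yl)-4,5-dihydro-1,3-oxazol-2-yl]-6-methoxyphenyl}methanesulfonamide (enantiomer chosen for the 3R configuration of 38), 1,8-bis(dimethylamino)naphthalene, THF, rt; then NiCl2(2,9-dimethyl-1,10-phenanthroline) (cat.), LiCl, slow addition of 36 to 2 mM, rt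
Reagents that add atoms: none
Why: Zerovalent nickel, formed from NiCl2 by divalent chromium, inserts into the C2–I bond with retention, and the alkenyl group passes to trivalent chromium to give 37, which adds to the C3 aldehyde and is released as the carbinol on work-up. The closest known reaction type is the Nozaki–Hiyama–Kishi macrocyclisation of an alkenyl iodide onto an aldehyde, including β-iodo enones and chiral sulfonamide ligands on chromium. The 14-membered ring closes in the 14-exo-trig mode (C2 attacks C3, the C=O bond lies outside the ring), and slow addition to high dilution favours it over oligomerisation. The new stereocentre C3 is controlled by the ligand on chromium, which must deliver C2 to the Re face of the aldehyde (3R, hydroxyl syn to the C4 oxygen); the substrate offers only methyl against methylene at the quaternary C4 and, with a non-chelating silyl ether, leans weakly to the other face. Chemoselectivity for the aldehyde over the C9 and C14 ketones rests on the low basicity and low ketone reactivity of alkenylchromium reagents, which also spares the enolisable C8 centre and the silyl ethers. The (E) geometry of C1=C2, needed so that C14 and C3 end up trans, should be kept by stereoretentive insertion and transmetalation at room temperature.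

Step 22
Reactants: 38 macrocyclic carbinol of step 21
Product: 39 (1E,3R,4R,8S,12R,13S)-13-(tert-butyldimethylsilyloxy)-8-[(tert-butyldimethylsilyloxy)methyl]-4,12-dimethyl-9,14-dioxo-1-(propan-2-yl)-4-(triethylsilyloxy)cyclotetradec-1-en-3-yl methanesulfonate
Conditions: (MeSO2)2O, Et3N, DMAP (cat.), CH2Cl2, −20 → 0 °C
Reagents that add atoms: methanesulfonic anhydride, CS(=O)(=O)OS(C)(=O)=O
Why: Sulfonylation of the only free hydroxyl with retention at C3; the anhydride avoids chloride ion, which could displace the allylic sulfonate, and the enone makes the allylic position reluctant to ionise.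

Step 23
Reactants: 39 mesylate of step 22
Product: 41 (1E,3S,4R,8S,12R,13S)-3,4-epoxy-13-hydroxy-8-(hydroxymethyl)-4,12-dimethyl-1-(propan-2-yl)cyclotetradec-1-ene-9,14-dione, via trihydroxy mesylate 40 (not isolated)
Conditions: aq. HF (48%), MeCN, 0 °C; then K2CO3 (excess), MeOH, 0 °C
Reagents that add atoms: none
Why: Acidic fluoride removes all three silyl ethers while the sulfonate and both ketones persist; after neutralisation, carbonate lets the C4 oxygen displace the C3 sulfonate in a 3-exo-tet Williamson closure with inversion (3R to 3S), giving the oxirane with C2 and C5 cis. In this order the oxirane never meets hydrogen fluoride and the C8 centre sees only brief cold carbonate.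

## Compound list

1 | (R)-linalool | C=C[C@](C)(O)CCC=C(C)C | starting material
2 | (3R)-3,7-dimethyl-3-(triethylsilyloxy)octa-1,6-diene | C=C[C@](C)(O[Si](CC)(CC)CC)CCC=C(C)C | intermediate
3 | 3,3-dimethyl-5-[(3R)-3-methyl-3-(triethylsilyloxy)pent-4-en-1-yl]-1,2,4-trioxolane (secondary ozonide of 2) | C=C[C@](C)(O[Si](CC)(CC)CC)CCC1OOC(C)(C)O1 | intermediate (not isolated)
4 | (4R)-4-methyl-4-(triethylsilyloxy)hex-5-enal | C=C[C@](C)(O[Si](CC)(CC)CC)CCC=O | intermediate
5 | trimethyl phosphonoacetate | COC(=O)CP(=O)(OC)OC | starting material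
6 | sodium salt of 5 (phosphonate carbanion) | COC(=O)[CH-]P(=O)(OC)OC.[Na+] | intermediate (not isolated)
7 | methyl (2E,6R)-6-methyl-6-(triethylsilyloxy)octa-2,7-dienoate | C=C[C@](C)(O[Si](CC)(CC)CC)CC/C=C/C(=O)OC | intermediate
8 | methyl (6R)-6-methyl-6-(triethylsilyloxy)oct-7-enoate | C=C[C@](C)(O[Si](CC)(CC)CC)CCCCC(=O)OC | intermediate
9 | (6R)-6-methyl-6-(triethylsilyloxy)oct-7-enoic acid | C=C[C@](C)(O[Si](CC)(CC)CC)CCCCC(=O)O | intermediate
10 | (4R)-4-benzyl-1,3-oxazolidin-2-one | O=C1N[C@H](Cc2ccccc2)CO1 | starting material
11 | (6R)-6-methyl-6-(triethylsilyloxy)oct-7-enoic pivalic anhydride | C=C[C@](C)(O[Si](CC)(CC)CC)CCCCC(=O)OC(=O)C(C)(C)C | intermediate (not isolated)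
12 | (4R)-4-benzyl-3-[(6R)-6-methyl-6-(triethylsilyloxy)oct-7-enoyl]-1,3-oxazolidin-2-one | C=C[C@](C)(O[Si](CC)(CC)CC)CCCCC(=O)N1C(=O)OC[C@H]1Cc1ccccc1 | intermediate
13 | (3R)-3,7-dimethyloct-6-enoic acid, (R)-citronellic acid | CC(C)=CCC[C@@H](C)CC(=O)O | starting material
14 | (4S)-4-benzyl-1,3-oxazolidin-2-one | O=C1N[C@@H](Cc2ccccc2)CO1 | starting material
15 | (3R)-3,7-dimethyloct-6-enoic pivalic anhydride | CC(C)=CCC[C@@H](C)CC(=O)OC(=O)C(C)(C)C | intermediate (not isolated)
16 | (4S)-4-benzyl-3-[(3R)-3,7-dimethyloct-6-enoyl]-1,3-oxazolidin-2-one | CC(C)=CCC[C@@H](C)CC(=O)N1C(=O)OC[C@@H]1Cc1ccccc1 | intermediate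
17 | sodium (Z)-enolate of 16 | CC(C)=CCC[C@@H](C)/C=C(\[O-])N1C(=O)OC[C@@H]1Cc1ccccc1.[Na+] | intermediate (not isolated)
18 | (4S)-4-benzyl-3-[(2S,3R)-2-hydroxy-3,7-dimethyloct-6-enoyl]-1,3-oxazolidin-2-one | CC(C)=CCC[C@@H](C)[C@H](O)C(=O)N1C(=O)OC[C@@H]1Cc1ccccc1 | intermediate
19 | (2S,3R)-2-hydroxy-N-methoxy-N,3,7-trimethyloct-6-enamide | CC(C)=CCC[C@@H](C)[C@H](O)C(=O)N(C)OC | intermediate
20 | (2S,3R)-2-(tert-butyldimethylsilyloxy)-N-methoxy-N,3,7-trimethyloct-6-enamide | CC(C)=CCC[C@@H](C)[C@H](O[Si](C)(C)C(C)(C)C)C(=O)N(C)OC | intermediate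
21 | isobutylmagnesium bromide | CC(C)C[Mg]Br | starting material
22 | (5S,6R)-5-(tert-butyldimethylsilyloxy)-2,6,10-trimethylundec-9-en-4-one | CC(C)=CCC[C@@H](C)[C@H](O[Si](C)(C)C(C)(C)C)C(=O)CC(C)C | intermediate
23 | lithium enolate of 22 on the C1 side (enolate geometry immaterial) | CC(C)=CCC[C@@H](C)[C@H](O[Si](C)(C)C(C)(C)C)C([O-])=CC(C)C.[Li+] | intermediate (not isolated)
24 | (1Z,4S,5R)-4-(tert-butyldimethylsilyloxy)-1-hydroxy-5,9-dimethyl-2-(propan-2-yl)deca-1,8-dien-3-one, enol form of the 2-formyl ketone | CC(C)=CCC[C@@H](C)[C@H](O[Si](C)(C)C(C)(C)C)C(=O)/C(=C\O)C(C)C | intermediate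
25 | (1E,4S,5R)-4-(tert-butyldimethylsilyloxy)-1-iodo-5,9-dimethyl-2-(propan-2-yl)deca-1,8-dien-3-one | CC(C)=CCC[C@@H](C)[C@H](O[Si](C)(C)C(C)(C)C)C(=O)/C(C(C)C)=C/I | intermediate
26 | diisobutylaluminium alkoxide of the C14 carbinol derived from 25 (both C14 epimers) | CC(C)=CCC[C@@H](C)[C@H](O[Si](C)(C)C(C)(C)C)C(O[Al](CC(C)C)CC(C)C)/C(C(C)C)=C/I | intermediate (not isolated)
27 | (1E,4S,5R)-4-(tert-butyldimethylsilyloxy)-1-iodo-5,9-dimethyl-2-(propan-2-yl)deca-1,8-dien-3-yl acetate, both C3 epimers | CC(C)=CCC[C@@H](C)[C@H](O[Si](C)(C)C(C)(C)C)C(OC(C)=O)/C(C(C)C)=C/I | intermediate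
28 | secondary ozonide of 27 at the trisubstituted alkene (3,3-dimethyl-1,2,4-trioxolane) | CC1(C)OOC(CC[C@@H](C)[C@H](O[Si](C)(C)C(C)(C)C)C(OC(C)=O)/C(C(C)C)=C/I)O1 | intermediate (not isolated)
29 | (4R,5S,7E)-5-(tert-butyldimethylsilyloxy)-8-iodo-4-methyl-1-oxo-7-(propan-2-yl)oct-7-en-6-yl acetate, both C6 epimers | O=CCC[C@@H](C)[C@H](O[Si](C)(C)C(C)(C)C)C(OC(C)=O)/C(C(C)C)=C/I | intermediate
30 | dibutylboron (Z)-enolate of 12 | C=C[C@](C)(O[Si](CC)(CC)CC)CCC/C=C(\OB(CCCC)CCCC)N1C(=O)OC[C@H]1Cc1ccccc1 | intermediate (not isolated)
31 | (4R)-4-benzyl-3-[(2R,3S,6R,7S,9E)-8-acetoxy-7-(tert-butyldimethylsilyloxy)-3-hydroxy-10-iodo-6-methyl-2-[(4R)-4-methyl-4-(triethylsilyloxy)hex-5-en-1-yl]-9-(propan-2-yl)dec-9-enoyl]-1,3-oxazolidin-2-one, both C8 epimers of the acyl chain | C=C[C@](C)(O[Si](CC)(CC)CC)CCC[C@@H](C(=O)N1C(=O)OC[C@H]1Cc1ccccc1)[C@@H](O)CC[C@@H](C)[C@H](O[Si](C)(C)C(C)(C)C)C(OC(C)=O)/C(C(C)C)=C/I | intermediate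
32 | (2S,3S,6R,7S,9E)-7-(tert-butyldimethylsilyloxy)-10-iodo-6-methyl-2-[(4R)-4-methyl-4-(triethylsilyloxy)hex-5-en-1-yl]-9-(propan-2-yl)dec-9-ene-1,3,8-triol, both C8 epimers | C=C[C@](C)(O[Si](CC)(CC)CC)CCC[C@@H](CO)[C@@H](O)CC[C@@H](C)[C@H](O[Si](C)(C)C(C)(C)C)C(O)/C(C(C)C)=C/I | intermediate
33 | (2S,3S,6R,7S,9E)-1,7-bis(tert-butyldimethylsilyloxy)-10-iodo-6-methyl-2-[(4R)-4-methyl-4-(triethylsilyloxy)hex-5-en-1-yl]-9-(propan-2-yl)dec-9-ene-3,8-diol, both C8 epimers | C=C[C@](C)(O[Si](CC)(CC)CC)CCC[C@@H](CO[Si](C)(C)C(C)(C)C)[C@@H](O)CC[C@@H](C)[C@H](O[Si](C)(C)C(C)(C)C)C(O)/C(C(C)C)=C/I | intermediate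
34 | (2S,6R,7S,9E)-1,7-bis(tert-butyldimethylsilyloxy)-10-iodo-6-methyl-2-[(4R)-4-methyl-4-(triethylsilyloxy)hex-5-en-1-yl]-9-(propan-2-yl)dec-9-ene-3,8-dione | C=C[C@](C)(O[Si](CC)(CC)CC)CCC[C@@H](CO[Si](C)(C)C(C)(C)C)C(=O)CC[C@@H](C)[C@H](O[Si](C)(C)C(C)(C)C)C(=O)/C(C(C)C)=C/I | intermediate
35 | secondary ozonide of 34 at the terminal vinyl group (1,2,4-trioxolan-3-yl on C4) | C1OOC(O1)[C@](C)(O[Si](CC)(CC)CC)CCC[C@@H](CO[Si](C)(C)C(C)(C)C)C(=O)CC[C@@H](C)[C@H](O[Si](C)(C)C(C)(C)C)C(=O)/C(C(C)C)=C/I | intermediate (not isolated)
36 | (2R,6S,10R,11S,13E)-11-(tert-butyldimethylsilyloxy)-6-[(tert-butyldimethylsilyloxy)methyl]-14-iodo-2,10-dimethyl-7,12-dioxo-13-(propan-2-yl)-2-(triethylsilyloxy)tetradec-13-enal | O=C[C@](C)(O[Si](CC)(CC)CC)CCC[C@@H](CO[Si](C)(C)C(C)(C)C)C(=O)CC[C@@H](C)[C@H](O[Si](C)(C)C(C)(C)C)C(=O)/C(C(C)C)=C/I | intermediate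
37 | alkenylchromium species from 36 (trivalent chromium at C2, drawn as the dichloride without the sulfonamide ligand) | O=C[C@](C)(O[Si](CC)(CC)CC)CCC[C@@H](CO[Si](C)(C)C(C)(C)C)C(=O)CC[C@@H](C)[C@H](O[Si](C)(C)C(C)(C)C)C(=O)/C(C(C)C)=C/[Cr](Cl)Cl | intermediate (not isolated)
38 | (1E,3R,4R,8S,12R,13S)-13-(tert-butyldimethylsilyloxy)-8-[(tert-butyldimethylsilyloxy)methyl]-3-hydroxy-4,12-dimethyl-1-(propan-2-yl)-4-(triethylsilyloxy)cyclotetradec-1-ene-9,14-dione | CC(C)/C1=C\[C@@H](O)[C@](C)(O[Si](CC)(CC)CC)CCC[C@@H](CO[Si](C)(C)C(C)(C)C)C(=O)CC[C@@H](C)[C@H](O[Si](C)(C)C(C)(C)C)C1=O | intermediate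
39 | (1E,3R,4R,8S,12R,13S)-13-(tert-butyldimethylsilyloxy)-8-[(tert-butyldimethylsilyloxy)methyl]-4,12-dimethyl-9,14-dioxo-1-(propan-2-yl)-4-(triethylsilyloxy)cyclotetradec-1-en-3-yl methanesulfonate | CC(C)/C1=C\[C@@H](OS(C)(=O)=O)[C@](C)(O[Si](CC)(CC)CC)CCC[C@@H](CO[Si](C)(C)C(C)(C)C)C(=O)CC[C@@H](C)[C@H](O[Si](C)(C)C(C)(C)C)C1=O | intermediate
40 | (1E,3R,4R,8S,12R,13S)-4,13-dihydroxy-8-(hydroxymethyl)-4,12-dimethyl-9,14-dioxo-1-(propan-2-yl)cyclotetradec-1-en-3-yl methanesulfonate | CC(C)/C1=C\[C@@H](OS(C)(=O)=O)[C@](C)(O)CCC[C@@H](CO)C(=O)CC[C@@H](C)[C@H](O)C1=O | intermediate (not isolated)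
41 | (1E,3S,4R,8S,12R,13S)-3,4-epoxy-13-hydroxy-8-(hydroxymethyl)-4,12-dimethyl-1-(propan-2-yl)cyclotetradec-1-ene-9,14-dione | CC(C)/C1=C\[C@@H]2O[C@]2(C)CCC[C@@H](CO)C(=O)CC[C@@H](C)[C@H](O)C1=O | target

## Step count and least certain steps

Total step count: 23. Longest linear sequence: 17 steps (13 to 41, steps 7–23); the other branch (1 to 12) is 6 steps.

**Step 21 (key step).** The most likely failure is poor facial selectivity at the C3 aldehyde. The quaternary C4 distinguishes the faces only by methyl against methylene, the ring imposes its own conformational demands, and the ligand may be mismatched with both. Oligomerisation and loss of alkene geometry through a metal allenolate are lesser risks. The fallback sets out from 36 and returns at 41. The cyclisation is run so as to favour the other epimer (antipodal ligand, or no ligand if the substrate bias is enough), giving the (3S)-carbinol F1. PPh3 and hexachloroacetone convert F1 into the allylic chloride F2 with inversion at C3, which places the leaving group where the sulfonate of 39 stands. Aqueous HF in MeCN then gives the trihydroxy chloride F3, and K2CO3 in MeOH closes the oxirane with a second inversion to 41. Either C3 epimer from the ring closure therefore leads to the same oxirane.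

**Step 13.** The most likely failure is formation of a mixture of alkene isomers. The iodide enters by addition–elimination, and the preference for iodine trans to the acyl group, though expected from allylic strain, is not enforced by the mechanism. The fallback sets out from 20 and returns at 27. iBu2AlH at −78 °C reduces 20 to the aldehyde (2S,3R)-2-(tert-butyldimethylsilyloxy)-3,7-dimethyloct-6-enal F4. Reductive coupling of F4 with 3-methyl-1-(trimethylsilyl)but-1-yne (Ni(cod)2, PBu3, Et3B; zerovalent nickel) adds hydrogen and the aldehyde carbon cis across the alkyne, with the C–C bond forming at the carbon remote from silicon. This gives the alkenylsilane carbinol F5 with silicon trans to C14 by mechanism. Acetylation (Ac2O, pyridine) gives F6, and ipso-iododesilylation with N-iodosuccinimide in (CF3)2CHOH at 0 °C, which retains geometry, gives 27. The remote trisubstituted alkene may compete for the iodinating agent, so the reagent is kept at one equivalent and the temperature low.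

**Step 12.** The most likely failure is enolisation toward C13 instead of C1, which would cause epimerisation at C13 or formylation on the wrong side, because the silyloxy group acidifies that methine. The fallback sets out from 22 and returns at 24. Heating 22 with tert-butoxybis(dimethylamino)methane, which condenses only at a methylene carbon, gives the enaminone F7. Mild hydrolysis (AcOH, NaOAc, aqueous THF) converts F7 into 24 without any strong base.

**Step 20.** The most likely failure is over-oxidation: attack of ozone on the iodo-enone alkene or on iodine once the vinyl group is consumed, since the end point rests on a rate difference. The fallback sets out from 34 and returns at 36. Dihydroxylation with OsO4 (cat.) and N-methylmorpholine N-oxide, which strongly prefers the electron-rich terminal alkene, gives the diol F8. NaIO4 on silica gel then cleaves F8 to 36.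

**Step 23.** The most likely failure is enolisation at C8 during the carbonate stage (epimerisation or loss of water from the β-hydroxy ketone), or slow removal of the hindered C13 silyl ether, which would expose the allylic sulfonate to the acid for a long time. The fallback sets out from 39 and returns at 41. Bu4NF (1.2 equiv) in THF at 0 °C cleaves the C4 triethylsilyl ether, and the alkoxide closes the oxirane while C13 and C19 stay silylated, giving the bis-silyl epoxide F9. The two tert-butyldimethylsilyl groups of F9 are then removed with nearly neutral Et3N·3HF in MeCN to give 41.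

## Further compounds

F1 | step 21 | (1E,3S,4R,8S,12R,13S)-13-(tert-butyldimethylsilyloxy)-8-[(tert-butyldimethylsilyloxy)methyl]-3-hydroxy-4,12-dimethyl-1-(propan-2-yl)-4-(triethylsilyloxy)cyclotetradec-1-ene-9,14-dione (C3 epimer of 38) | CC(C)/C1=C\[C@H](O)[C@](C)(O[Si](CC)(CC)CC)CCC[C@@H](CO[Si](C)(C)C(C)(C)C)C(=O)CC[C@@H](C)[C@H](O[Si](C)(C)C(C)(C)C)C1=O
F2 | step 21 | (2E,4R,5R,9S,13R,14S)-14-(tert-butyldimethylsilyloxy)-9-[(tert-butyldimethylsilyloxy)methyl]-4-chloro-5,13-dimethyl-2-(propan-2-yl)-5-(triethylsilyloxy)cyclotetradec-2-ene-1,10-dione (3R chloride in target numbering) | CC(C)/C1=C\[C@@H](Cl)[C@](C)(O[Si](CC)(CC)CC)CCC[C@@H](CO[Si](C)(C)C(C)(C)C)C(=O)CC[C@@H](C)[C@H](O[Si](C)(C)C(C)(C)C)C1=O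
F3 | step 21 | (2E,4R,5R,9S,13R,14S)-4-chloro-5,14-dihydroxy-9-(hydroxymethyl)-5,13-dimethyl-2-(propan-2-yl)cyclotetradec-2-ene-1,10-dione | CC(C)/C1=C\[C@@H](Cl)[C@](C)(O)CCC[C@@H](CO)C(=O)CC[C@@H](C)[C@H](O)C1=O
F4 | step 13 | (2S,3R)-2-(tert-butyldimethylsilyloxy)-3,7-dimethyloct-6-enal | CC(C)=CCC[C@@H](C)[C@H](O[Si](C)(C)C(C)(C)C)C=O
F5 | step 13 | (1E,4S,5R)-4-(tert-butyldimethylsilyloxy)-5,9-dimethyl-2-(propan-2-yl)-1-(trimethylsilyl)deca-1,8-dien-3-ol, both C3 epimers | CC(C)=CCC[C@@H](C)[C@H](O[Si](C)(C)C(C)(C)C)C(O)/C(C(C)C)=C/[Si](C)(C)C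
F6 | step 13 | (1E,4S,5R)-4-(tert-butyldimethylsilyloxy)-5,9-dimethyl-2-(propan-2-yl)-1-(trimethylsilyl)deca-1,8-dien-3-yl acetate, both C3 epimers | CC(C)=CCC[C@@H](C)[C@H](O[Si](C)(C)C(C)(C)C)C(OC(C)=O)/C(C(C)C)=C/[Si](C)(C)C
F7 | step 12 | (1E,4S,5R)-4-(tert-butyldimethylsilyloxy)-1-(dimethylamino)-5,9-dimethyl-2-(propan-2-yl)deca-1,8-dien-3-one | CC(C)=CCC[C@@H](C)[C@H](O[Si](C)(C)C(C)(C)C)C(=O)/C(C(C)C)=C/N(C)C
F8 | step 20 | 1,2-diol from dihydroxylation of the terminal vinyl group of 34 (both epimers at the new carbinol carbon C3) | OCC(O)[C@](C)(O[Si](CC)(CC)CC)CCC[C@@H](CO[Si](C)(C)C(C)(C)C)C(=O)CC[C@@H](C)[C@H](O[Si](C)(C)C(C)(C)C)C(=O)/C(C(C)C)=C/I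
F9 | step 23 | (1E,3S,4R,8S,12R,13S)-13-(tert-butyldimethylsilyloxy)-8-[(tert-butyldimethylsilyloxy)methyl]-3,4-epoxy-4,12-dimethyl-1-(propan-2-yl)cyclotetradec-1-ene-9,14-dione | CC(C)/C1=C\[C@@H]2O[C@]2(C)CCC[C@@H](CO[Si](C)(C)C(C)(C)C)C(=O)CC[C@@H](C)[C@H](O[Si](C)(C)C(C)(C)C)C1=O
A1 | alternative 1 | 14-membered carbocyclic C8 carboxylic acid with C9 hydroxyl, (E)-C5=C6 alkene, C3–C4 oxirane, C13 tert-butyldimethylsilyl ether and C14 triethylsilyl ether | CC(C)/C1=C\[C@@H]2O[C@]2(C)/C=C/C[C@@H](C(=O)O)[C@H](O)CC[C@@H](C)[C@H](O[Si](C)(C)C(C)(C)C)[C@H]1O[Si](CC)(CC)CC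
A2 | alternative 2 | macrocyclic vinyl oxirane with triethylsilyl ethers at C9 and C14 and tert-butyldimethylsilyl ethers at C13 and C19 | CC(C)/C1=C\[C@@H]2O[C@]2(C)CCC[C@@H](CO[Si](C)(C)C(C)(C)C)[C@@H](O[Si](CC)(CC)CC)CC[C@@H](C)[C@H](O[Si](C)(C)C(C)(C)C)[C@H]1O[Si](CC)(CC)CC
A3 | alternative 3 | 14-membered cycloalkyne (C9≡C10) with C3–C4 oxirane, C13 and C14 tert-butyldimethylsilyl ethers and C19 4-methoxybenzyl ether | C1C[C@@H](C)[C@H](O[Si](C)(C)C(C)(C)C)[C@@H](O[Si](C)(C)C(C)(C)C)/C(C(C)C)=C/[C@@H]2O[C@]2(C)CCC[C@@H](COCc2ccc(OC)cc2)C#1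
A4 | alternative 3 | but-2-yne | CC#CC
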